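It was impossible to read either answer straight off the runs, since birch, oak and larch each stopped at 5.00 min, earlier than Saturday's 10 min and Monday's 20 min.

| setting | birch | oak | larch | Monday's | Saturday's |
|---|---|---|---|---|---|
| substrate | 0.070 M | 0.28 M | 0.050 M | 0.20 M | 0.050 M |
| other conformer | 0.050 M | 0.050 M | 0.049 M | 0.0250 M | 0.0500 M |
| remark | run made earlier | run made earlier | run made earlier |  |  |
| time |  |  |  | 20 min | 10 min |

| run | time / min | target / % |
|---|---|---|
| birch | 0.417 | 1.3 |
| birch | 0.667 | 3.4 |
| birch | 1.00 | 3.6 |
| birch | 2.00 | 6.1 |
| birch | 3.00 | 9.3 |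
| birch | 5.00 | 14.4 |
| oak | 0.833 | 4.5 |
| oak | 1.50 | 6.7 |
| oak | 2.50 | 10.4 |
| oak | 3.00 | 11.9 |
| oak | 4.00 | 15.1 |
| oak | 5.00 | 16.4 |
| larch | 1.00 | 3.6 |
| larch | 2.00 | 6.5 |
| larch | 3.00 | 9.4 |
| larch | 4.00 | 10.9 |
| larch | 5.00 | 13.1 |

(standard deviation of a reading: 0.5 percentage points)

- which one finishes higher in amount of target, in percent of the substrate and other conformer together charged ("neither" within 2 percentage points) (Monday's / Saturday's / neither)
- amount of target at the end, in percent of the substrate and other conformer together charged, Monday's
- amount of target at the end, in percent of the substrate and other conformer together charged, Saturday's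

- the numbers in the tables scatter by 0.5 percentage points (one standard deviation)
- in a conversion other conformer counts as not yet reacted; third conformer counts as reacted

To carry the curves that far I chose, without claiming a mechanism, to let the rise of c(target) slow with the square of its distance from a ceiling Y, an apparent second-order decay, which integrates to a share of the ceiling equal to θ over one plus θ. The larch readings at 2.00 min and 5.00 min gave Y = 40.5 % and a rise time τ of 10.5 min, so Saturday's, nearly the larch charge, has a reduced time θ, its time over τ, of 0.955 and should reach 19.8 %. The larch reading at 3.00 min, kept out of that reckoning, tested the curve, which gave 9.00 % against 9.4 % read. For Monday's I took the oak curve, with Y = 43.2 % and τ = 8.17 min, so θ = 2.45 and 30.7 %. On the larch curve Monday's would give 26.6 %, so θ by itself named the winner but not the amount.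

The forecast chose Monday's, with 33 % and 21 %, both above mine, and of Monday's it said “so I take about 33%, with wide uncertainty”.

The flasks gave 32.8 % for Monday's and 20.8 % for Saturday's, so Monday's finished higher.

    other conformer ⇌ third conformer (K = 2.00, k = 0.0490 min⁻¹)
    other conformer → isomer of the product A (k = 0.0300 min⁻¹)
    third conformer → third product (k = 0.180 min⁻¹)
    substrate ⇌ other conformer (K = 0.950, k = 0.180 min⁻¹)
    other conformer ⇌ dormant form (K = 0.800, k = 0.00750 min⁻¹)
    target ⇌ isomer of the product B (K = 0.470, k = 0.0300 min⁻¹)
    substrate → target (k = 0.0650 min⁻¹)

Of that gap of 12 percentage points, time carried 7.2 points on average over the orders of changing. Saturday's flask read at 25 min instead has θ = 2.39, which I reckoned as 28.6 % target, and it held 29.8 %, beside 21.4 % third product.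

The runs are simulated on assumed constants; scatter was added.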